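**Retrosynthetic overview**
- No ring is formed: both benzene rings are bought intact. The target comes from a bis-MOM 1,3-diketone by acid removal of the two MOM ethers.
- Key disconnection: the ArC(=O)–CH2 bond. The aldehyde carbon of the ring-A aldehyde (as its carbene-derived Breslow intermediate, an aroyl anion) is joined to the bromomethyl carbon of a phenacyl bromide (an α-keto cation equivalent). Both carbons are normally electrophilic.
- Ring-A aldehyde ⇐ 2,4-dihydroxybenzaldehyde: C3-prenylation, then 4-O-MOM / 2-O-Me differentiation through the chelated 2-OH.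
- Ring-B partner ⇐ 2-bromo-4'-hydroxyacetophenone by O-MOM protection.

**Assumption:** the target has no stereocentre (achiral, diketo/enol tautomers), so "single enantiomer" needs no stereocontrol.

**Catalyst T** (used in step 4) = 3-(2,6-diisopropylphenyl)-5,6,7,8-tetrahydro-4H-cyclohepta[d]thiazol-3-ium perchlorate, CC(C)c1cccc(C(C)C)c1[n+]1csc2CCCCCc12.[O-]Cl(=O)(=O)=O

Step 1
Reactants: 1 2,4-dihydroxybenzaldehyde
Product: 2 2,4-dihydroxy-3-(3-methylbut-2-en-1-yl)benzaldehyde
Conditions: prenyl bromide (1.1 equiv), 10% aq KOH, 0 °C → rt, 12 h; acidify, chromatography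
Reagents that add atoms: prenyl bromide (1-bromo-3-methylbut-2-ene), CC(C)=CCBr
Why: Nuclear prenylation (phenoxide C-alkylation): in water the resorcinolate oxygens are hydrogen-bonded, so the allylic bromide attacks mainly at C3 between the two oxygens, giving 2 in modest yield (roughly 25–40% expected) after removal of 5-prenyl and O-prenyl isomers; no stereocentre is formed.

Step 2
Reactants: 2 2,4-dihydroxy-3-(3-methylbut-2-en-1-yl)benzaldehyde
Product: 4 2-methoxy-4-(methoxymethoxy)-3-(3-methylbut-2-en-1-yl)benzaldehyde, via 4-O-MOM phenol 3 (not isolated)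
Conditions: MOMCl (1.05 equiv), K2CO3 (3 equiv), acetone, 0 °C → rt; then MeI (3 equiv), 56 °C
Reagents that add atoms: chloromethyl methyl ether (MOMCl), COCCl; iodomethane (MeI), CI
Why: Two sequential Williamson etherifications: the 2-OH is hydrogen-bonded to the formyl group, so the free, more acidic 4-OH takes the MOM group first, and the chelated 2-OH is then methylated by excess MeI at reflux.

Step 3
Reactants: 5 2-bromo-1-(4-hydroxyphenyl)ethan-1-one
Product: 6 2-bromo-1-[4-(methoxymethoxy)phenyl]ethan-1-one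
Conditions: MOMBr (1.2 equiv), then i-Pr2NEt (1.3 equiv) dropwise, CH2Cl2, 0 °C
Reagents that add atoms: bromomethyl methyl ether (MOMBr), COCBr
Why: Williamson-type O-alkylation with an oxocarbenium-like halide, which outruns self-alkylation of the weakly nucleophilic 4-acylphenoxide; the bromide reagent avoids Br/Cl exchange at the phenacyl carbon.

Step 4
Reactants: 4 2-methoxy-4-(methoxymethoxy)-3-(3-methylbut-2-en-1-yl)benzaldehyde; 6 2-bromo-1-[4-(methoxymethoxy)phenyl]ethan-1-one
Product: 8 1-[2-methoxy-4-(methoxymethoxy)-3-(3-methylbut-2-en-1-yl)phenyl]-3-[4-(methoxymethoxy)phenyl]propane-1,3-dione, via Breslow intermediate 7 (not isolated)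
Conditions: 4 (1.2 equiv), catalyst T (20 mol%), i-Pr2NEt (2 equiv), degassed MeCN, Ar, 40 °C; 6 added by syringe pump over 4 h
Reagents that add atoms: none
Why: Proposed new method: NHC-catalysed aldehyde umpolung in which the thiazol-2-ylidene adds to 4 to give the Breslow enaminol 7 (an aroyl anion equivalent) that is captured at carbon by the highly SN2- and SET-reactive phenacyl bromide 6 (direct displacement, or electron transfer followed by ketyl/phenacyl radical recombination), after which the azolium alkoxide collapses to diketone 8 and releases the carbene; the closest known reaction types are intramolecular SN2 closures of Breslow intermediates onto alkyl tosylates or bromides, intermolecular NHC coupling of aryl aldehydes with benzhydryl bromides, and radical NHC ketone synthesis from aldehydes and redox-active esters, while the ortho-OMe/prenyl flank suppresses homo-benzoin and slow addition of 6 under a weak hindered amine base limits Darzens condensation, carbene alkylation and C-alkylation of the product enol.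

Step 5
Reactants: 8 1-[2-methoxy-4-(methoxymethoxy)-3-(3-methylbut-2-en-1-yl)phenyl]-3-[4-(methoxymethoxy)phenyl]propane-1,3-dione
Product: 9 1-[4-hydroxy-2-methoxy-3-(3-methylbut-2-en-1-yl)phenyl]-3-(4-hydroxyphenyl)propane-1,3-dione
Conditions: 3 M aq HCl, MeOH, 40 °C, 1–2 h (TLC control)
Reagents that add atoms: none
Why: Acid-catalysed acetal exchange (MOM transacetalisation to methanol) frees both phenols; the 2-OMe blocks flavone-type cyclodehydration of the diketone, and the mild temperature keeps the o-prenylphenol from closing to a chroman.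

**Compound list**
1 | 2,4-dihydroxybenzaldehyde | O=Cc1ccc(O)cc1O | starting material
2 | 2,4-dihydroxy-3-(3-methylbut-2-en-1-yl)benzaldehyde | CC(C)=CCc1c(O)ccc(C=O)c1O | intermediate
3 | 2-hydroxy-4-(methoxymethoxy)-3-(3-methylbut-2-en-1-yl)benzaldehyde (4-O-MOM phenol, formed in situ) | COCOc1ccc(C=O)c(O)c1CC=C(C)C | intermediate
4 | 2-methoxy-4-(methoxymethoxy)-3-(3-methylbut-2-en-1-yl)benzaldehyde | COCOc1ccc(C=O)c(OC)c1CC=C(C)C | intermediate
5 | 2-bromo-1-(4-hydroxyphenyl)ethan-1-one | O=C(CBr)c1ccc(O)cc1 | starting material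
6 | 2-bromo-1-[4-(methoxymethoxy)phenyl]ethan-1-one | COCOc1ccc(C(=O)CBr)cc1 | intermediate
7 | Breslow intermediate: enaminol from 4 and the thiazol-2-ylidene of catalyst T (formed in situ, enol C=C geometry not fixed) | COCOc1ccc(C(O)=C2SC3=C(N2c4c(C(C)C)cccc4C(C)C)CCCCC3)c(OC)c1CC=C(C)C | intermediate
8 | 1-[2-methoxy-4-(methoxymethoxy)-3-(3-methylbut-2-en-1-yl)phenyl]-3-[4-(methoxymethoxy)phenyl]propane-1,3-dione | COCOc1ccc(C(=O)CC(=O)c2ccc(OCOC)c(CC=C(C)C)c2OC)cc1 | intermediate
9 | 1-[4-hydroxy-2-methoxy-3-(3-methylbut-2-en-1-yl)phenyl]-3-(4-hydroxyphenyl)propane-1,3-dione (CNP0308388.0, achiral) | COc1c(C(=O)CC(=O)c2ccc(O)cc2)ccc(O)c1CC=C(C)C | target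

**Step count:** 5 steps in total. Longest linear sequence: 4 steps (steps 1, 2, 4, 5); step 3 is a one-step side branch.

**Three steps most likely to fail**

Step 4 (key coupling). This is the untested step. Possible failures are alkylation of the free carbene by 6, reductive debromination of 6, Darzens epoxide formation, addition of a phenacyl radical to the prenyl alkene, and C-alkylation of the product enol. The fallback keeps the same bond and polarity but uses a stoichiometric masked acyl anion. It sets out from 4 and 6 and comes back at 8. Aldehyde 4 is converted with propane-1,3-dithiol and catalytic iodine in CHCl3 into 2-[2-methoxy-4-(methoxymethoxy)-3-(3-methylbut-2-en-1-yl)phenyl]-1,3-dithiane F4. Bromoketone 6 is reduced with NaBH4 in MeOH to racemic 2-bromo-1-[4-(methoxymethoxy)phenyl]ethan-1-ol F5, which is closed in the same pot with K2CO3 to racemic 2-[4-(methoxymethoxy)phenyl]oxirane F6. Dithiane F4 is deprotonated with n-BuLi in THF at −78 °C and opens F6 at its terminal carbon to give the racemic hydroxy dithiane F7. Dess–Martin oxidation gives the keto dithiane F8. Hydrolysis with MeI and CaCO3 in aqueous MeCN unmasks the second carbonyl and delivers 8.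

Step 1 (C3-prenylation). Yield and regioselectivity are low, with 5-prenyl, O-prenyl and diprenyl by-products. The fallback replaces direct alkylation by halogenation and cross-coupling. It sets out from 1 and comes back at 4. Compound 1 is iodinated between the two hydroxyls with ICl in AcOH to give 2,4-dihydroxy-3-iodobenzaldehyde F1. The one-pot MOMCl/K2CO3 then MeI sequence of step 2 gives, through 2-hydroxy-3-iodo-4-(methoxymethoxy)benzaldehyde F2, the fully protected 3-iodo-2-methoxy-4-(methoxymethoxy)benzaldehyde F3. Stille coupling of F3 with tributyl(3-methylbut-2-en-1-yl)stannane (Pd(PPh3)4, DMF, 90 °C, linear-selective transfer) gives 4.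

Step 5 (MOM removal). Brønsted acid can cyclise the 3-prenyl-4-hydroxy unit to a 2,2-dimethylchroman. The fallback changes the protecting group to one removed by fluoride. It sets out from 2 and 5 and comes back at 9. Compound 2 is silylated at the free 4-OH with TIPSCl and imidazole to give 2-hydroxy-3-(3-methylbut-2-en-1-yl)-4-(triisopropylsilyloxy)benzaldehyde F9. Methylation with MeI and Ag2O gives 2-methoxy-3-(3-methylbut-2-en-1-yl)-4-(triisopropylsilyloxy)benzaldehyde F10. Compound 5 is silylated with TIPSOTf and 2,6-lutidine to give 2-bromo-1-[4-(triisopropylsilyloxy)phenyl]ethan-1-one F11. The carbene coupling of step 4 then proceeds through the silylated Breslow intermediate F12 to the bis-TIPS diketone F13. TBAF buffered with AcOH in THF at 0 °C gives 9.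

**Further compounds**
F1 | step 1 | 2,4-dihydroxy-3-iodobenzaldehyde | O=Cc1ccc(O)c(I)c1O
F2 | step 1 | 2-hydroxy-3-iodo-4-(methoxymethoxy)benzaldehyde | COCOc1ccc(C=O)c(O)c1I
F3 | step 1 | 3-iodo-2-methoxy-4-(methoxymethoxy)benzaldehyde | COCOc1ccc(C=O)c(OC)c1I
F4 | step 4 | 2-[2-methoxy-4-(methoxymethoxy)-3-(3-methylbut-2-en-1-yl)phenyl]-1,3-dithiane | COCOc1ccc(C2SCCCS2)c(OC)c1CC=C(C)C
F5 | step 4 | 2-bromo-1-[4-(methoxymethoxy)phenyl]ethan-1-ol (racemic) | COCOc1ccc(C(O)CBr)cc1
F6 | step 4 | 2-[4-(methoxymethoxy)phenyl]oxirane (racemic) | COCOc1ccc(C2CO2)cc1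
F7 | step 4 | 2-{2-[2-methoxy-4-(methoxymethoxy)-3-(3-methylbut-2-en-1-yl)phenyl]-1,3-dithian-2-yl}-1-[4-(methoxymethoxy)phenyl]ethan-1-ol (racemic) | COCOc1ccc(C(O)CC2(SCCCS2)c2ccc(OCOC)c(CC=C(C)C)c2OC)cc1
F8 | step 4 | 2-{2-[2-methoxy-4-(methoxymethoxy)-3-(3-methylbut-2-en-1-yl)phenyl]-1,3-dithian-2-yl}-1-[4-(methoxymethoxy)phenyl]ethan-1-one | COCOc1ccc(C(=O)CC2(SCCCS2)c2ccc(OCOC)c(CC=C(C)C)c2OC)cc1
F9 | step 5 | 2-hydroxy-3-(3-methylbut-2-en-1-yl)-4-(triisopropylsilyloxy)benzaldehyde | CC(C)[Si](Oc1ccc(C=O)c(O)c1CC=C(C)C)(C(C)C)C(C)C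
F10 | step 5 | 2-methoxy-3-(3-methylbut-2-en-1-yl)-4-(triisopropylsilyloxy)benzaldehyde | CC(C)[Si](Oc1ccc(C=O)c(OC)c1CC=C(C)C)(C(C)C)C(C)C
F11 | step 5 | 2-bromo-1-[4-(triisopropylsilyloxy)phenyl]ethan-1-one | CC(C)[Si](Oc1ccc(C(=O)CBr)cc1)(C(C)C)C(C)C
F12 | step 5 | Breslow intermediate from F10 and the thiazol-2-ylidene of catalyst T (formed in situ, enol C=C geometry not fixed) | CC(C)[Si](Oc1ccc(C(O)=C2SC3=C(N2c4c(C(C)C)cccc4C(C)C)CCCCC3)c(OC)c1CC=C(C)C)(C(C)C)C(C)C
F13 | step 5 | 1-[2-methoxy-3-(3-methylbut-2-en-1-yl)-4-(triisopropylsilyloxy)phenyl]-3-[4-(triisopropylsilyloxy)phenyl]propane-1,3-dione | CC(C)[Si](Oc1ccc(C(=O)CC(=O)c2ccc(O[Si](C(C)C)(C(C)C)C(C)C)c(CC=C(C)C)c2OC)cc1)(C(C)C)C(C)C
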